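**Plan**

1. Chromene numbering is used (O1, C2, C3, C4, C4a, C5–C8, C8a); "lavandulyl" means (2R)-5-methyl-2-(prop-1-en-2-yl)hex-4-en-1-yl. The retrosynthesis cuts C6–CH(Ph) (side chain, through an enol lactone), then C4a–C5 and C6–C7 of the carbocycle, then O1–C8a and C4–C4a of the pyranone, then C8–prenyl and C8–CH2(lavandulyl).
2. Forward: (S)-lavandulyl iodide → doubly alkylated mixed malonate (C8) → methyl ketone → β-diketone → dihydropyranone ring (first ring) → carbocycle (last ring) by acylketene C-acylation → side chain by carbene-catalysed annulation → lactone opening.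
3. Enabling feature: ring C4a/C5/C6/C7/C8/C8a is a 1,3,5-trioxygenated (polyketide) ring. C4a is the nucleophilic α-carbon of the pyranone vinylogous ester O1–C8a=C4a–C4=O and C8 is quaternary, so a C7(=O)–C6H=C5=O ketene carried on C8 can acylate C4a–H, and the ring cannot aromatise.
4. Stereochemistry: the lavandulyl centre comes from an oxazolidinone alkylation; C8 from a chiral phase-transfer prenylation; C2 from methyl (R)-3-hydroxybutanoate and C3 from a Fráter–Seebach methylation; the benzylic centre from the chiral carbene catalyst.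

Key step: step 17

Remark (assumption): in the two catalyst-controlled steps (7 and 18) the sense of induction on these new substrates is taken from the closest analogies; the catalyst antipode is the one that gives the configuration drawn, and the other antipode is used if the sense proves reversed.

**Route**

Step 1
Reactants: 1 (4S)-4-benzyl-1,3-oxazolidin-2-one; 2 3-methylbut-2-enoyl chloride
Product: 3 (4S)-4-benzyl-3-(3-methylbut-2-enoyl)-1,3-oxazolidin-2-one
Conditions: n-BuLi, THF, −78 °C; then 2, −78 to 0 °C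
Reagents that add atoms: none
Why: N-acylation of the lithiated oxazolidinone (acyl substitution) should attach the auxiliary cleanly.

Step 2
Reactants: 3; 4 1-bromo-3-methylbut-2-ene (prenyl bromide)
Product: 5 (4S)-4-benzyl-3-[(2S)-5-methyl-2-(prop-1-en-2-yl)hex-4-enoyl]-1,3-oxazolidin-2-one
Conditions: NaN(SiMe3)2, THF, −78 °C; then 4, −78 to −40 °C
Reagents that add atoms: none
Why: Evans-type auxiliary alkylation in its deconjugative form: γ-deprotonation gives the chelated Z(O)-dienolate, which should be alkylated at the α-carbon on the face away from the benzyl group, setting the (2S) centre and leaving the isopropenyl group.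

Step 3
Reactants: 5
Product: 6 (S)-lavandulol [(2S)-5-methyl-2-(prop-1-en-2-yl)hex-4-en-1-ol]
Conditions: LiBH4, MeOH (1 equiv), Et2O, 0 °C
Reagents that add atoms: none
Why: Reductive cleavage of the imide by borohydride should release the primary alcohol and the auxiliary without touching the stereocentre or the olefins.

Step 4
Reactants: 6
Product: 7 (S)-lavandulyl iodide [(2S)-1-iodo-5-methyl-2-(prop-1-en-2-yl)hex-4-ene]
Conditions: I2, PPh3, imidazole, CH2Cl2, 0 °C to rt
Reagents that add atoms: iodine, [I][I]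
Why: Appel-type iodination of a primary alcohol proceeds at the CH2 group only, so the adjacent stereocentre is not involved.

Step 5
Reactants: 8 3-tert-butoxy-3-oxopropanoic acid; 9 2,2-diphenylethanol
Product: 10 tert-butyl 2,2-diphenylethyl propanedioate
Conditions: DCC, DMAP (cat.), CH2Cl2, 0 °C to rt
Reagents that add atoms: none
Why: Steglich esterification should give the mixed malonate whose two unlike esters are needed for the later face discrimination and for selective unmasking.

Step 6
Reactants: 10; 7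
Product: 11 1-tert-butyl 3-(2,2-diphenylethyl) 2-[(2R)-lavandulyl]propanedioate (both C2 epimers)
Conditions: NaH, THF/DMF, 0 to 60 °C
Reagents that add atoms: none
Why: Malonic ester alkylation (SN2) of the primary iodide by the sodium enolate; the malonate CH is left unassigned because it is deprotonated again in step 7.

Step 7
Reactants: 11; 4
Product: 12 1-tert-butyl 3-(2,2-diphenylethyl) (2S)-2-(3-methylbut-2-en-1-yl)-2-[(2R)-lavandulyl]propanedioate
Conditions: 4 (3 equiv), chiral N-spiro bis(binaphthyl)ammonium bromide bearing 3,4,5-trifluorophenyl groups at the 3,3′-positions (5 mol%), 50% aq KOH, toluene, −40 °C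
Reagents that add atoms: none
Why: Asymmetric phase-transfer alkylation of an α-substituted mixed malonate: the chiral ammonium cation pairs with the enolate and distinguishes its faces through the unlike tert-butyl and diphenylethyl esters, so the reactive allylic bromide should set the quaternary (S) centre under catalyst control.

Step 8
Reactants: 12
Product: 13 (2S)-2-(tert-butoxycarbonyl)-5-methyl-2-[(2R)-lavandulyl]hex-4-enoic acid
Conditions: KOH, MeOH/THF/H2O, 40 °C; then 1 M HCl to pH 3
Reagents that add atoms: potassium hydroxide, [K+].[OH-] (carboxyl oxygen)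
Why: Chemoselective saponification: the primary alkyl ester should be hydrolysed while the tert-butyl ester on the same quaternary carbon resists hydroxide.

Step 9
Reactants: 13
Product: 15 tert-butyl (2S)-2-acetyl-5-methyl-2-[(2R)-lavandulyl]hex-4-enoate, via acid chloride 14 (not isolated)
Conditions: 1-chloro-N,N,2-trimethylprop-1-en-1-amine, CH2Cl2, 0 °C; then Me2CuLi, Et2O, −78 °C
Reagents that add atoms: 1-chloro-N,N,2-trimethylprop-1-en-1-amine, CC(C)=C(Cl)N(C)C (chlorine of 14); lithium dimethylcuprate, [Li+].C[Cu-]C (methyl of 15)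
Why: Neutral acid chloride formation followed by organocuprate acylation should stop at the methyl ketone and leave the hindered tert-butyl ester and the olefins untouched.

Step 10
Reactants: 16 methyl (3R)-3-hydroxybutanoate
Product: 17 methyl (2R,3R)-3-hydroxy-2-methylbutanoate
Conditions: LiN(i-Pr)2 (2.2 equiv), THF, −78 to −20 °C; MeI, DMPU, −78 to 0 °C
Reagents that add atoms: iodomethane, CI
Why: Fráter–Seebach alkylation: the chelated lithium alkoxide enolate should be methylated anti to the C3 substituent, setting (2R) from the (3R) carbinol.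

Step 11
Reactants: 17
Product: 18 methyl (2R,3R)-3-(tert-butyldimethylsilyloxy)-2-methylbutanoate
Conditions: TBSCl, imidazole, DMF, rt
Reagents that add atoms: tert-butyldimethylsilyl chloride, CC(C)(C)[Si](C)(C)Cl
Why: Silylation of the secondary alcohol protects it during the acylation of step 13.

Step 12
Reactants: 18
Product: 19 (2R,3R)-3-(tert-butyldimethylsilyloxy)-2-methylbutanoic acid
Conditions: LiOH, THF/MeOH/H2O, 0 °C to rt; then 1 M HCl
Reagents that add atoms: lithium hydroxide, [Li+].[OH-] (carboxyl oxygen)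
Why: Mild saponification of the methyl ester should give the acid without epimerising the α-centre or cleaving the silyl ether.

Step 13
Reactants: 15; 19
Product: 21 tert-butyl (2S)-2-[(4R,5R)-5-(tert-butyldimethylsilyloxy)-4-methyl-3-oxohexanoyl]-5-methyl-2-[(2R)-lavandulyl]hex-4-enoate, via acid chloride 20 (not isolated)
Conditions: 19, 1-chloro-N,N,2-trimethylprop-1-en-1-amine, CH2Cl2, 0 °C; then 15, MgBr2·OEt2, i-Pr2NEt, CH2Cl2, 0 °C to rt
Reagents that add atoms: 1-chloro-N,N,2-trimethylprop-1-en-1-amine, CC(C)=C(Cl)N(C)C (chlorine of 20)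
Why: Soft-enolisation crossed Claisen C-acylation: MgBr2 chelates the β-keto ester of 15 so that the amine forms its only possible (methyl) enolate, which should be acylated at carbon by 20, and the low temperature limits ketene-mediated epimerisation α to the acyl chloride.

Step 14
Reactants: 21
Product: 23 tert-butyl (2S)-2-[(2R,3R)-2,3-dimethyl-4-oxo-3,4-dihydro-2H-pyran-6-yl]-5-methyl-2-[(2R)-lavandulyl]hex-4-enoate, via hydroxy diketone 22 (not isolated)
Conditions: HF·pyridine, THF, 0 °C to rt; then TsOH·H2O (cat.), CH2Cl2, rt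
Reagents that add atoms: none
Why: Desilylation and acid-catalysed cyclodehydration of the δ-hydroxy-β-diketone: only the hindered ketone lies in a six-membered relation to the hydroxyl, so one dihydropyranone should form, with retention at C2 and without enolising C3.

Step 15
Reactants: 23
Product: 25 (2S)-2-[(2R,3R)-2,3-dimethyl-4-oxo-3,4-dihydro-2H-pyran-6-yl]-5-methyl-2-[(2R)-lavandulyl]hex-4-enoic acid, via trimethylsilyl ester 24 (not isolated)
Conditions: Me3SiOTf, 2,6-lutidine, CH2Cl2, 0 °C; then pH 4 aqueous buffer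
Reagents that add atoms: trimethylsilyl trifluoromethanesulfonate, C[Si](C)(C)OS(=O)(=O)C(F)(F)F (silyl group of 24)
Why: Silyl-triflate cleavage of the tert-butyl ester (loss of isobutene, then hydrolysis of the silyl ester) avoids the protic acid that would threaten the prenyl and lavandulyl olefins; the acid is used at once because it is a vinylogous β-keto acid.

Step 16
Reactants: 25; 26 Meldrum's acid (2,2-dimethyl-1,3-dioxane-4,6-dione)
Product: 28 5-[(2R)-2-[(2R,3R)-2,3-dimethyl-4-oxo-3,4-dihydro-2H-pyran-6-yl]-1-hydroxy-5-methyl-2-[(2R)-lavandulyl]hex-4-en-1-ylidene]-2,2-dimethyl-1,3-dioxane-4,6-dione, via acid chloride 27 (not isolated)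
Conditions: 1-chloro-N,N,2-trimethylprop-1-en-1-amine, CH2Cl2, 0 °C; then 26, DMAP (2 equiv), CH2Cl2, 0 °C to rt; cold aq KHSO4 wash
Reagents that add atoms: 1-chloro-N,N,2-trimethylprop-1-en-1-amine, CC(C)=C(Cl)N(C)C (chlorine of 27)
Why: C-acylation of Meldrum's acid through the N-acylpyridinium gives the enolised 5-acyl derivative, the standard precursor of an α-oxoketene (the quaternary carbon is R by the sequence rule in this enol form, with the spatial arrangement unchanged).

Step 17
Reactants: 28
Product: 31 (2R,3R,8S)-5-hydroxy-2,3-dimethyl-8-(3-methylbut-2-en-1-yl)-8-[(2R)-lavandulyl]-2,3-dihydro-4H-chromene-4,7(8H)-dione, via carboxy acylketene 29 (not isolated), via acylketene 30 (not isolated)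
Conditions: toluene (0.005 M), 90 °C, slow addition, N2
Reagents that add atoms: none
Why: Proposed new method: on warming, 28 should lose acetone by retro-hetero-Diels–Alder fragmentation and then CO2 to give the α-oxoketene 30, whose central ketene carbon (future C5) is attacked by C5 of the dihydropyranone (future C4a, the α-carbon of the vinylogous ester and β-carbon of the O1–C8a=C4a enol ether), and loss of the C4a proton from the oxocarbenium/enolate zwitterion gives the hydrogen-bonded 5-hydroxy-4,7-dione 31. The closest known reactions are the thermal C-acylations of enol, enamine and arene carbons by α-oxoketenes generated from acyl Meldrum's acids, dioxinones or activated malonates (4-hydroxycoumarin- and 4-hydroxypyranone-forming cyclocondensations, intramolecular Friedel–Crafts acylations with Meldrum's acid derivatives), but a dihydropyranone C–H has not served as the acceptor. The carbocycle closes in a six-membered, tetralone-type mode: the acyl carbon, tethered through C6, C7 and C8 to C8a, attacks the adjacent sp2 carbon C4a (6-endo with respect to the C4a=C8a bond), the geometry of a 4-arylbutanoyl-to-tetralone cyclisation. No stereocentre is created; C8 is carried in from step 7, and because it is quaternary the C7 ketone cannot enolise toward it, so the ketene forms only on the C6 side and the product cannot aromatise. The selectivity needed is C-acylation at C4a rather than ene or [2+2] capture of the ketene by the prenyl olefin on C8 (also a six-membered closure) or ketene dimerisation; it is expected from donation by O1 into C4a, from the irreversible loss of the triply activated C4a–H after attack and from high dilution, and it is the main uncertainty of the route.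

Step 18
Reactants: 31; 32 3-phenylprop-2-ynal
Product: 33 enol lactone of 34 closed through O5 [(4S)-4-phenyl-3,4-dihydro-2H-pyran-2-one ring fused to C5–C6 of 31 with the lactone oxygen on C5; other centres 2R 3R 8S and lavandulyl R as in 31]
Conditions: 32 (1.5 equiv), N-mesityl triazolium chloride fused to a cis-1-amino-2-indanol-derived morpholine ring (10 mol%), toluene, 40 °C
Reagents that add atoms: none
Why: Carbene-catalysed annulation (Coates–Claisen type): the catalyst turns the ynal into an α,β-unsaturated acyl azolium, C6 of the cyclic 1,3-dione adds to its β-carbon on the face left open by the aminoindanol backbone, which should set the (S) benzylic centre, and O-acylation by the C5 enol oxygen releases the catalyst (a lactone through O7 would converge in step 19).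

Step 19
Reactants: 33
Product: 34 (3S)-3-[(2R,3R,8S)-5-hydroxy-2,3-dimethyl-8-(3-methylbut-2-en-1-yl)-8-[(2R)-lavandulyl]-4,7-dioxo-3,4,7,8-tetrahydro-2H-chromen-6-yl]-3-phenylpropanoic acid (CNP0150579.1)
Conditions: LiOH (3 equiv), THF/H2O, 0 °C; then 1 M HCl to pH 3
Reagents that add atoms: lithium hydroxide, [Li+].[OH-] (carboxyl oxygen)
Why: Hydrolysis of the enol lactone by acyl–oxygen cleavage (the vinylogous acid enolate is an excellent leaving group) under cold conditions in which the trione is present as its anion, so C3 is not enolised; mild acidification frees the acid.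

**Compound list**

1 | (4S)-4-benzyl-1,3-oxazolidin-2-one | O=C1N[C@@H](Cc2ccccc2)CO1 | starting material
2 | 3-methylbut-2-enoyl chloride | CC(C)=CC(=O)Cl | starting material
3 | (4S)-4-benzyl-3-(3-methylbut-2-enoyl)-1,3-oxazolidin-2-one | CC(C)=CC(=O)N1[C@@H](Cc2ccccc2)COC1=O | intermediate
4 | 1-bromo-3-methylbut-2-ene | CC(C)=CCBr | starting material
5 | (4S)-4-benzyl-3-[(2S)-5-methyl-2-(prop-1-en-2-yl)hex-4-enoyl]-1,3-oxazolidin-2-one | C=C(C)[C@H](CC=C(C)C)C(=O)N1[C@@H](Cc2ccccc2)COC1=O | intermediate
6 | (S)-lavandulol | C=C(C)[C@H](CC=C(C)C)CO | intermediate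
7 | (S)-lavandulyl iodide | C=C(C)[C@H](CC=C(C)C)CI | intermediate
8 | 3-tert-butoxy-3-oxopropanoic acid | CC(C)(C)OC(=O)CC(=O)O | starting material
9 | 2,2-diphenylethanol | OCC(c1ccccc1)c1ccccc1 | starting material
10 | tert-butyl 2,2-diphenylethyl propanedioate | CC(C)(C)OC(=O)CC(=O)OCC(c1ccccc1)c1ccccc1 | intermediate
11 | 1-tert-butyl 3-(2,2-diphenylethyl) 2-[(2R)-lavandulyl]propanedioate (C2 epimers) | C=C(C)[C@H](CC=C(C)C)CC(C(=O)OCC(c1ccccc1)c1ccccc1)C(=O)OC(C)(C)C | intermediate
12 | 1-tert-butyl 3-(2,2-diphenylethyl) (2S)-2-(3-methylbut-2-en-1-yl)-2-[(2R)-lavandulyl]propanedioate | C=C(C)[C@H](CC=C(C)C)C[C@](C(=O)OCC(c1ccccc1)c1ccccc1)(CC=C(C)C)C(=O)OC(C)(C)C | intermediate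
13 | (2S)-2-(tert-butoxycarbonyl)-5-methyl-2-[(2R)-lavandulyl]hex-4-enoic acid | C=C(C)[C@H](CC=C(C)C)C[C@](C(=O)O)(CC=C(C)C)C(=O)OC(C)(C)C | intermediate
14 | tert-butyl (2R)-2-(chlorocarbonyl)-5-methyl-2-[(2R)-lavandulyl]hex-4-enoate (not isolated) | C=C(C)[C@H](CC=C(C)C)C[C@](C(=O)Cl)(CC=C(C)C)C(=O)OC(C)(C)C | intermediate
15 | tert-butyl (2S)-2-acetyl-5-methyl-2-[(2R)-lavandulyl]hex-4-enoate | C=C(C)[C@H](CC=C(C)C)C[C@](C(C)=O)(CC=C(C)C)C(=O)OC(C)(C)C | intermediate
16 | methyl (3R)-3-hydroxybutanoate | C[C@@H](O)CC(=O)OC | starting material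
17 | methyl (2R,3R)-3-hydroxy-2-methylbutanoate | O[C@H](C)[C@@H](C)C(=O)OC | intermediate
18 | methyl (2R,3R)-3-(tert-butyldimethylsilyloxy)-2-methylbutanoate | CC(C)(C)[Si](C)(C)O[C@H](C)[C@@H](C)C(=O)OC | intermediate
19 | (2R,3R)-3-(tert-butyldimethylsilyloxy)-2-methylbutanoic acid | CC(C)(C)[Si](C)(C)O[C@H](C)[C@@H](C)C(=O)O | intermediate
20 | (2R,3R)-3-(tert-butyldimethylsilyloxy)-2-methylbutanoyl chloride (not isolated) | CC(C)(C)[Si](C)(C)O[C@H](C)[C@@H](C)C(=O)Cl | intermediate
21 | tert-butyl (2S)-2-[(4R,5R)-5-(tert-butyldimethylsilyloxy)-4-methyl-3-oxohexanoyl]-5-methyl-2-[(2R)-lavandulyl]hex-4-enoate | C=C(C)[C@H](CC=C(C)C)C[C@](C(=O)CC(=O)[C@H](C)[C@@H](C)O[Si](C)(C)C(C)(C)C)(CC=C(C)C)C(=O)OC(C)(C)C | intermediate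
22 | tert-butyl (2S)-2-[(4R,5R)-5-hydroxy-4-methyl-3-oxohexanoyl]-5-methyl-2-[(2R)-lavandulyl]hex-4-enoate (not isolated) | C=C(C)[C@H](CC=C(C)C)C[C@](C(=O)CC(=O)[C@H](C)[C@@H](C)O)(CC=C(C)C)C(=O)OC(C)(C)C | intermediate
23 | tert-butyl (2S)-2-[(2R,3R)-2,3-dimethyl-4-oxo-3,4-dihydro-2H-pyran-6-yl]-5-methyl-2-[(2R)-lavandulyl]hex-4-enoate | C=C(C)[C@H](CC=C(C)C)C[C@](C1=CC(=O)[C@H](C)[C@@H](C)O1)(CC=C(C)C)C(=O)OC(C)(C)C | intermediate
24 | trimethylsilyl ester of 25 (not isolated) | C=C(C)[C@H](CC=C(C)C)C[C@](C1=CC(=O)[C@H](C)[C@@H](C)O1)(CC=C(C)C)C(=O)O[Si](C)(C)C | intermediate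
25 | (2S)-2-[(2R,3R)-2,3-dimethyl-4-oxo-3,4-dihydro-2H-pyran-6-yl]-5-methyl-2-[(2R)-lavandulyl]hex-4-enoic acid | C=C(C)[C@H](CC=C(C)C)C[C@](C1=CC(=O)[C@H](C)[C@@H](C)O1)(CC=C(C)C)C(=O)O | intermediate
26 | Meldrum's acid (2,2-dimethyl-1,3-dioxane-4,6-dione) | CC1(C)OC(=O)CC(=O)O1 | starting material
27 | acid chloride of 25 (2S; not isolated) | C=C(C)[C@H](CC=C(C)C)C[C@](C1=CC(=O)[C@H](C)[C@@H](C)O1)(CC=C(C)C)C(=O)Cl | intermediate
28 | 5-acyl Meldrum's acid of 25, enol form (name as in step 16) | C=C(C)[C@H](CC=C(C)C)C[C@](C1=CC(=O)[C@H](C)[C@@H](C)O1)(CC=C(C)C)C(O)=C2C(=O)OC(C)(C)OC2=O | intermediate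
29 | (4S)-4-[(2R,3R)-2,3-dimethyl-4-oxo-3,4-dihydro-2H-pyran-6-yl]-7-methyl-4-[(2R)-lavandulyl]-3-oxo-2-(oxomethylidene)oct-6-enoic acid (not isolated) | C=C(C)[C@H](CC=C(C)C)C[C@](C1=CC(=O)[C@H](C)[C@@H](C)O1)(CC=C(C)C)C(=O)C(=C=O)C(=O)O | intermediate
30 | (4S)-4-[(2R,3R)-2,3-dimethyl-4-oxo-3,4-dihydro-2H-pyran-6-yl]-7-methyl-4-[(2R)-lavandulyl]octa-1,6-diene-1,3-dione (not isolated) | C=C(C)[C@H](CC=C(C)C)C[C@](C1=CC(=O)[C@H](C)[C@@H](C)O1)(CC=C(C)C)C(=O)C=C=O | intermediate
31 | (2R,3R,8S)-5-hydroxy-2,3-dimethyl-8-(3-methylbut-2-en-1-yl)-8-[(2R)-lavandulyl]-2,3-dihydro-4H-chromene-4,7(8H)-dione | C=C(C)[C@H](CC=C(C)C)C[C@]1(CC=C(C)C)C(=O)C=C(O)C2=C1O[C@H](C)[C@@H](C)C2=O | intermediate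
32 | 3-phenylprop-2-ynal | O=CC#Cc1ccccc1 | starting material
33 | enol lactone of 34 through O5 (4S benzylic centre) | C=C(C)[C@H](CC=C(C)C)C[C@]1(CC=C(C)C)C(=O)C3=C(OC(=O)C[C@H]3c4ccccc4)C2=C1O[C@H](C)[C@@H](C)C2=O | intermediate
34 | (3S)-3-[(2R,3R,8S)-5-hydroxy-2,3-dimethyl-8-(3-methylbut-2-en-1-yl)-8-[(2R)-lavandulyl]-4,7-dioxo-3,4,7,8-tetrahydro-2H-chromen-6-yl]-3-phenylpropanoic acid | C=C(C)[C@H](CC=C(C)C)C[C@]1(CC=C(C)C)C(=O)C([C@@H](CC(=O)O)c2ccccc2)=C(O)C2=C1O[C@H](C)[C@@H](C)C2=O | target

**Step count and risks**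

Total steps: 19. Longest linear sequence: 15 (steps 1–4, 6–9, 13–19).

Steps most likely to fail:

1. Step 17. The ketene may be captured by the prenyl olefin on C8 (ene or [2+2] closure) or may dimerise, instead of acylating C4a. The fallback uses known reactions only; it sets out from 25 and returns at 31. Acid 25 is esterified with Me3SiCHN2 in toluene/MeOH to the methyl ester of 25 F1. F1 is iodinated at C5 of the pyranone (I2, pyridine, CH2Cl2) to the 5-iodopyranone F2. Stille coupling of F2 with tributyl(1-ethoxyvinyl)stannane (Pd(PPh3)4, CuI, CsF, DMF) gives the 5-(1-ethoxyvinyl)pyranone F3, and dilute HCl hydrolyses it to the 5-acetylpyranone F4. LiN(SiMe3)2 in THF at −78 °C then effects a Dieckmann condensation of the acetyl enolate of F4 onto the methyl ester, which gives 31.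

2. Step 7. The catalyst may discriminate poorly between the enolate faces when the α-substituent is the bulky, chiral lavandulyl group. The fallback replaces catalyst control by separation of diastereomers; it sets out from 11 and returns at 13. Alkylation of 11 with 4 and NaH in DMF gives 12 together with the C2 epimer of 12 F5. Saponification as in step 8 gives 13 and the C2 epimer of 13 F6. Acid 13 is separated from F6 by crystallisation as the 1-phenylethylammonium salt of 13 F7 (amine antipode chosen for selective crystallisation with 13) and is freed with dilute HCl.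

3. Step 18. Facial selectivity may be poor, or C–C bond formation slow, at C6, which is flanked by the quaternary C8. The fallback changes the activation mode from acyl azolium to iminium catalysis; it sets out from 31 and returns at 33. Michael addition of 31 to (E)-cinnamaldehyde with the appropriate antipode of α,α-diphenylprolinol trimethylsilyl ether (PhCO2H co-catalyst, CH2Cl2) gives the cyclic hemiacetal (lactol) of the adduct F8, and oxidation of F8 with PhI(OAc)2 and catalytic TEMPO gives 33.

**Further compounds**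

F1 | step 17 | methyl (2S)-2-[(2R,3R)-2,3-dimethyl-4-oxo-3,4-dihydro-2H-pyran-6-yl]-5-methyl-2-[(2R)-lavandulyl]hex-4-enoate | C=C(C)[C@H](CC=C(C)C)C[C@](C1=CC(=O)[C@H](C)[C@@H](C)O1)(CC=C(C)C)C(=O)OC
F2 | step 17 | methyl (2S)-2-[(2R,3R)-5-iodo-2,3-dimethyl-4-oxo-3,4-dihydro-2H-pyran-6-yl]-5-methyl-2-[(2R)-lavandulyl]hex-4-enoate | C=C(C)[C@H](CC=C(C)C)C[C@](C1=C(I)C(=O)[C@H](C)[C@@H](C)O1)(CC=C(C)C)C(=O)OC
F3 | step 17 | methyl (2S)-2-[(2R,3R)-5-(1-ethoxyethenyl)-2,3-dimethyl-4-oxo-3,4-dihydro-2H-pyran-6-yl]-5-methyl-2-[(2R)-lavandulyl]hex-4-enoate | C=C(C)[C@H](CC=C(C)C)C[C@](C1=C(C(=C)OCC)C(=O)[C@H](C)[C@@H](C)O1)(CC=C(C)C)C(=O)OC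
F4 | step 17 | methyl (2S)-2-[(2R,3R)-5-acetyl-2,3-dimethyl-4-oxo-3,4-dihydro-2H-pyran-6-yl]-5-methyl-2-[(2R)-lavandulyl]hex-4-enoate | C=C(C)[C@H](CC=C(C)C)C[C@](C1=C(C(C)=O)C(=O)[C@H](C)[C@@H](C)O1)(CC=C(C)C)C(=O)OC
F5 | step 7 | 1-tert-butyl 3-(2,2-diphenylethyl) (2R)-2-(3-methylbut-2-en-1-yl)-2-[(2R)-lavandulyl]propanedioate | C=C(C)[C@H](CC=C(C)C)C[C@@](C(=O)OCC(c1ccccc1)c1ccccc1)(CC=C(C)C)C(=O)OC(C)(C)C
F6 | step 7 | (2R)-2-(tert-butoxycarbonyl)-5-methyl-2-[(2R)-lavandulyl]hex-4-enoic acid | C=C(C)[C@H](CC=C(C)C)C[C@@](C(=O)O)(CC=C(C)C)C(=O)OC(C)(C)C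
F7 | step 7 | 1-phenylethanaminium salt of 13 (amine stereochemistry not shown) | C=C(C)[C@H](CC=C(C)C)C[C@](C(=O)[O-])(CC=C(C)C)C(=O)OC(C)(C)C.CC([NH3+])c1ccccc1
F8 | step 18 | lactol corresponding to 33 (hemiacetal carbon in place of the lactone carbonyl; both anomers) | C=C(C)[C@H](CC=C(C)C)C[C@]1(CC=C(C)C)C(=O)C3=C(OC(O)C[C@H]3c4ccccc4)C2=C1O[C@H](C)[C@@H](C)C2=O
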